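The target readings of oak and alder are the guide to three new flasks.

| flask | starting material | remark | time |
|---|---|---|---|
| oak | 0.0056 M | run made earlier |  |
| alder | 0.023 M | run made earlier |  |
| spring | 0.0050 M |  | 2.5 min |
| midnight | 0.010 M |  | 2.5 min |
| noon | 0.020 M |  | 2.5 min |

| run | time / s | target / % |
|---|---|---|
| oak | 10.0 | 0.9 |
| oak | 15.0 | 2.2 |
| oak | 30.0 | 3.3 |
| oak | 80.0 | 9.2 |
| alder | 10.0 | 0 |
| alder | 25.0 | 2.8 |
| alder | 50.0 | 7.4 |
| alder | 80.0 | 15.7 |

(each reading ± 0.5 percentage points)

- percent here means starting material units held: one self-condensation product counts as two
- what is said of target includes crystals
- crystals is a solid; its amount is given per volume of the solution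
- on the list of suspects stand: 2 starting material -> self-condensation product; intermediate -> target; crystals <-> target; target -> over-reaction product; starting material -> intermediate
- the concentration of target that is asked is that of its free form alone
- "hardly changes" means that all values lie within two and a half points (for a concentration: within two and a half percent of the largest)

- [target] (only what is free in solution) at the end for spring, midnight, noon, in this order
- the shape of the row from first to last (rises all the way / falls all the way / hardly changes / rises, then falls / falls, then rises)

Steps of first order give the same percent of charge at any charge, and self-condensation, being second order, takes more from a larger charge. Yet at 80.0 s alder, the larger charge, reads 15.7 % and stands higher than oak at 9.2 %. Of the suspects, crystals lead that way, as a solid form sheltered from over-reaction. Taking crystal exchange as fast, free target stands at one ceiling (its solubility) in any flask while crystals are present.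

Where is that ceiling? Alder's 2.8 % at 25.0 s lies between oak's 2.2 % at 15.0 s and 3.3 % at 30.0 s. So within their scatter the two still read level when alder held 6.44 × 10⁻⁴ M of target, crystals counted. That scattered reading serves as a rough mark for the ceiling.

Does spring get there? Oak, charged with 0.0056 M against spring's 0.0050 M, held 5.15 × 10⁻⁴ M at 80.0 s, and spring runs twice that time, so this reckoning expects crystals in spring too.

The quantity to carry is the charge spread 4.00, noon's charge over spring's. Free target at a fixed percent of charge means a spread across the row equal to that factor; free target under one ceiling means a spread of about 1. This reckoning therefore puts all three flasks near the mark.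

The forecast gives 8.000 × 10⁻⁴ M, 0.0011 M and 0.0012 M, shape rises all the way, a spread of 1.50. It differs from this reckoning on spring, which it calls “probably still unsaturated”.

The flasks give 2.87 × 10⁻⁴ M, 2.99 × 10⁻⁴ M and 3.18 × 10⁻⁴ M, shape rises all the way.

    2 starting material → self-condensation product (k = 0.691 M⁻¹ s⁻¹)
    intermediate → target (k = 0.00754 s⁻¹)
    crystals ⇌ target, rate k3*(cs3 - [target]) while solid is left; crystals form when [target] > cs3 (solubility = 0.290 mM, k = 0.889 s⁻¹)
    target → over-reaction product (k = 0.0571 s⁻¹)
    starting material → intermediate (k = 0.0274 s⁻¹)

At 2.50 min spring holds crystals at 3.37 % of its charge. Free target spreads from spring to noon by 1.11 against the charge spread of 4.00, and from spring to midnight by 1.04 against a charge ratio of 2.00.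

The earlier runs and the new flask were generated by integration on assumed constants, noise included.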